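(The numbers in the tables stem from a simulated flask for an exercise; scatter was added.)

If a flask's yield simply grew in step with time and with concentration, one number read from one run would serve for all of these flasks.

| flask | electrophile | free base | protonated nucleophile | remark | time |
|---|---|---|---|---|---|
| gamma | 0.020 M | 4.5 equiv | 1.5 equiv | run made earlier |  |
| noon | 0.040 M | 3.00 equiv | 1.50 equiv |  | 5.0 h |
| dawn | 0.080 M | 3.00 equiv | 1.50 equiv |  | 5.0 h |
| midnight | 0.020 M | 3.00 equiv | 1.50 equiv |  | 5.0 h |
| winter | 0.060 M | 3.00 equiv | 1.50 equiv |  | 5.0 h |
| summer | 0.0060 M | 3.00 equiv | 1.50 equiv |  | 5.0 h |
| dusk | 0.030 M | 3.00 equiv | 1.50 equiv |  | 5.0 h |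

gamma run (percent of the electrophile charged): time / min: target / % = 20.0: 2.0; 40.0: 3.8; 60.0: 6.4; 80.0: 8.4; 120: 12.1

(standard deviation of a reading: 0.5 percentage points)

- the flasks put in order of amount of target, in percent of the electrophile charged, best first, at 5.0 h (noon / dawn / midnight / winter / summer / dusk)
- the same order at 1.0 h (noon / dawn / midnight / winter / summer / dusk)
- the amount of target, in percent of the electrophile charged of the flask you put first, at 5.0 h
- the amount of target, in percent of the electrophile charged of the flask you put last, at 5.0 h

- a reading or a percentage of target counts all its forms, free or not
- no earlier run changes the charge of free base; that part of a forecast is a guess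

The bench rule trusts the nearly straight gamma run. Its last reading, divided by its time and by its c(electrophile), gives a turnover pace of 3.02 /M/h, the share of electrophile turned per hour and per unit of concentration. Pace times c(electrophile) times time counts turns, and while turns stay small, the share made is simply the count. Summer has 0.0908 turns, so the line is still usable there.

But dawn has 10.0 times the concentration-and-time of gamma's last reading, and the line promises 121%, which is more than was charged. One turn falls at 0.0662 M for 5.0 h, below dawn's 0.080 M, so the straight line cannot hold up there.

Near that border I let the pace fall as for two partners used one for one (second order), and the share becomes turns divided by one plus turns. That gives 54.7% for dawn and 8.32% for summer. Gamma had more free base, and no run prices that, so keeping the pace unchanged is my guess. The flasks share their equivalents, so my order follows c(electrophile) at both times.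

The forecast gives dawn > winter > noon > dusk > midnight > summer at 5.0 h and dawn > winter > noon > dusk > midnight > summer at 1.0 h, with 56% first and 7.4% last. Its ground is: “All flasks share the same equivalents, so more concentrated means faster”. My summer stands above its number.

    electrophile + nucleophile → acid set free + target (k = 0.314 /M/min)
    nucleophile + acid set free ⇌ protonated nucleophile, settled at all times (K = 74200 /M)
    acid set free + free base ⇌ salt of the base (K = 4.56 × 10⁵ /M, k = 16.6 /M/min)
    crystals ⇌ target, rate k4*(cs4 - [target]) while solid is left; crystals form when [target] > cs4 (solubility = 0.690 mM, k = 0.319 /min)
    target → over-reaction product (k = 0.0128 /min)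

The flasks come out as dawn > winter > noon > dusk > midnight > summer at 5.0 h and dawn > winter > noon > dusk > midnight > summer at 1.0 h, with dawn at 54.7% and summer at 4.61% at 5.0 h. In dawn, 53.5% stood as crystals at 5.00 h, counted within its target, beside 5.42% over-reaction product and 40% of the electrophile; summer held 0% crystals and 11.9% over-reaction product, more than its target. Dawn's target moves by 5 points with protonated nucleophile at 1.21 equiv. For dawn's neighbour at 0.32 M, the pace gives 4.83 turns, hence 82.9%, and that flask holds 81.9%.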